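**Strategy.** The target is a δ,ε-unsaturated aldehyde: the CH2CHO arm on C3 and the exocyclic methylene next to C2 (pentanoic acid numbering) flank the C2–C3 bond, which is the retron of an oxy-Cope rearrangement. The two halves are therefore first tied through a sacrificial carbinol C–C bond in an (E,E)-1,5-dien-3-ol that carries the acid as a free (E)-enoic acid and the future dihydrofuran ring as a (Z)-enynol. One anionic [3,3] shift cuts the tether, forms C2–C3, sets both stereocentres from the single carbinol centre and releases the aldehyde arm and the 1,1-disubstituted alkene. Gold-catalysed 5-exo-dig ring closure, Vilsmeier formylation and acid unmasking complete the route.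

Key step: step 9

Assumption: the (S)-enantiomer of the TRIP phosphoric acid is taken to give the 4S carbinol in step 2 (the antipode would be used if the sense of induction proved opposite), and bromide 8 is taken as commercial.

**Step 1**
Reactants: 1 3-(trimethylsilyl)prop-2-ynal; 2 (triphenylphosphoranylidene)acetaldehyde
Product: 3 (2E)-5-(trimethylsilyl)pent-2-en-4-ynal
Conditions: CH2Cl2, rt
Reagents that add atoms: none
Why: Wittig olefination with a stabilised ylide is E-selective, and the ynal is far more electrophilic than the enal formed, so a single two-carbon homologation is expected.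

**Step 2**
Reactants: 3 (2E)-5-(trimethylsilyl)pent-2-en-4-ynal; 4 allenylboronic acid pinacol ester
Product: 6 (4S,5E)-8-(trimethylsilyl)oct-5-ene-1,7-diyn-4-ol, via O-pinacolboryl ether 5 (not isolated)
Conditions: (S)-TRIP (5 mol%), 4 Å MS, toluene, 0 °C; aqueous work-up
Reagents that add atoms: none
Why: Chiral phosphoric acid-catalysed propargylboration through a closed six-membered SE2′ transition state, in which the catalyst-bound boronate should deliver the propargyl group to one aldehyde face and set the 4S carbinol.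

**Step 3**
Reactants: 6 (4S,5E)-8-(trimethylsilyl)oct-5-ene-1,7-diyn-4-ol
Product: 7 (4S,5E)-4-(tert-butyldimethylsilyloxy)-8-(trimethylsilyl)oct-5-ene-1,7-diyne
Conditions: TBSCl, imidazole, DMF, rt
Reagents that add atoms: tert-butyldimethylsilyl chloride, CC(C)(C)[Si](C)(C)Cl
Why: Standard silylation of the secondary alcohol keeps the carbinol inert toward the organocopper reagent of step 5 and leaves the stereocentre untouched.

**Step 4**
Reactants: 8 2-(3-bromopropyl)-2-methyl-1,3-dioxolane
Product: 9 [3-(2-methyl-1,3-dioxolan-2-yl)propyl]magnesium bromide (used as solution)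
Conditions: Mg turnings, cat. 1,2-dibromoethane, Et2O, reflux
Reagents that add atoms: magnesium, [Mg]
Why: Grignard formation from a primary bromide; the dioxolane-masked ketone is inert to the organomagnesium.

**Step 5**
Reactants: 7 (4S,5E)-4-(tert-butyldimethylsilyloxy)-8-(trimethylsilyl)oct-5-ene-1,7-diyne; 9 [3-(2-methyl-1,3-dioxolan-2-yl)propyl]magnesium bromide
Product: 11 (2E,5S,6E)-5-(tert-butyldimethylsilyloxy)-3-[3-(2-methyl-1,3-dioxolan-2-yl)propyl]-9-(trimethylsilyl)nona-2,6-dien-8-ynoic acid, via alkenylcopper 10 (not isolated)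
Conditions: 9 + CuBr·SMe2 (1:1), Et2O–Me2S, −45 °C; then 7, −25 °C; then CO2 (1 atm), HMPA, P(OEt)3 (cat.), −25 °C → rt; aq. NH4Cl, then citric acid to pH 4
Reagents that add atoms: carbon dioxide, O=C=O
Why: Normant carbocupration adds the alkyl group and copper syn across the terminal alkyne (alkyl to the internal carbon), and carboxylation of the alkenylcopper with retention places CO2H cis to the new chain (2E); no stereocentre is formed and the silyl-capped internal alkyne should not react.

**Step 6**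
Reactants: 11 (2E,5S,6E)-5-(tert-butyldimethylsilyloxy)-3-[3-(2-methyl-1,3-dioxolan-2-yl)propyl]-9-(trimethylsilyl)nona-2,6-dien-8-ynoic acid
Product: 12 (2E,5S,6E)-5-hydroxy-3-[3-(2-methyl-1,3-dioxolan-2-yl)propyl]nona-2,6-dien-8-ynoic acid
Conditions: TBAF (3.5 equiv), THF, 0 °C → rt; citric acid work-up
Reagents that add atoms: none
Why: Fluoride-mediated desilylation cleaves both the O–TBS and the C(sp)–TMS bonds, and the (2E)-geometry prevents lactonisation of the liberated δ-hydroxy acid.

**Step 7**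
Reactants: 13 ethyl (2Z)-3-iodoprop-2-enoate; 14 methylmagnesium bromide
Product: 15 (3Z)-4-iodo-2-methylbut-3-en-2-ol
Conditions: Et2O, −78 → 0 °C; aq. NH4Cl
Reagents that add atoms: none
Why: Double Grignard addition to the ester gives the tertiary alcohol, and at low temperature the vinyl iodide and its Z-geometry should be retained.

**Step 8**
Reactants: 12 (2E,5S,6E)-5-hydroxy-3-[3-(2-methyl-1,3-dioxolan-2-yl)propyl]nona-2,6-dien-8-ynoic acid; 15 (3Z)-4-iodo-2-methylbut-3-en-2-ol
Product: 16 (2E,5S,6E,10Z)-5,12-dihydroxy-12-methyl-3-[3-(2-methyl-1,3-dioxolan-2-yl)propyl]trideca-2,6,10-trien-8-ynoic acid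
Conditions: PdCl2(PPh3)2 (3 mol%), CuI (6 mol%), Et3N, THF, rt; work-up at pH 4–5
Reagents that add atoms: none
Why: Sonogashira coupling of the terminal enyne with the vinyl iodide proceeds with retention of the Z-geometry and tolerates the free acid (as its ammonium salt) and both hydroxyl groups.

**Step 9**
Reactants: 16 (2E,5S,6E,10Z)-5,12-dihydroxy-12-methyl-3-[3-(2-methyl-1,3-dioxolan-2-yl)propyl]trideca-2,6,10-trien-8-ynoic acid
Product: 19 (2R,3S,6Z)-8-hydroxy-8-methyl-2-[5-(2-methyl-1,3-dioxolan-2-yl)pent-1-en-2-yl]-3-(2-oxoethyl)non-6-en-4-ynoic acid, via tripotassium salt 17 (not isolated), via tripotassium enolate 18 (not isolated)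
Conditions: KH (4 equiv), 18-crown-6 (4 equiv), THF, 0 °C → rt; AcOH quench at −78 °C
Reagents that add atoms: none
Why: KH converts 16 into tripotassium salt 17, whose C5 alkoxide triggers an anionic oxy-Cope ([3,3]) rearrangement in which the sacrificial C4–C5 bond breaks while C2–C7 forms, giving enolate 18; after protonation C5/C6 appear as the CH2CHO arm and C4 as the exocyclic methylene. The closest known reaction type is the alkoxide-accelerated oxy-Cope rearrangement of acyclic 1,5-dien-3-ols with 1,3-chirality transfer, and no ring is closed. C2 of 19 (2R) is set by the (2E)-enoate geometry and C3 of 19 (3S) by the (6E)-alkene geometry within a chair transition state in which carboxylate, enynyl group and oxyanion are all pseudo-equatorial, the last preference being reinforced by the alkyl chain on C3 of 16. The absolute sense therefore derives from the single (5S)-carbinol centre. The step needs the [3,3] shift to outrun retro-vinylogous-aldol cleavage of the alkoxide and epimerisation α to the carboxyl group; carrying the acid as its carboxylate makes the would-be leaving group a prohibitive dianionic dienolate and renders the α-proton non-acidic.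

**Step 10**
Reactants: 19 (2R,3S,6Z)-8-hydroxy-8-methyl-2-[5-(2-methyl-1,3-dioxolan-2-yl)pent-1-en-2-yl]-3-(2-oxoethyl)non-6-en-4-ynoic acid
Product: 20 4-methoxybenzyl (2R,3S,6Z)-8-hydroxy-8-methyl-2-[5-(2-methyl-1,3-dioxolan-2-yl)pent-1-en-2-yl]-3-(2-oxoethyl)non-6-en-4-ynoate
Conditions: O-(4-methoxybenzyl)-N,N′-diisopropylisourea, THF, rt
Reagents that add atoms: O-(4-methoxybenzyl)-N,N′-diisopropylisourea, CC(C)N=C(OCc1ccc(OC)cc1)NC(C)C
Why: Isourea-mediated O-alkylation esterifies only the carboxylic acid under neutral conditions, which protects it from the gold and chloroiminium reagents of step 11 without risk to the α-stereocentre or the aldehyde.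

**Step 11**
Reactants: 20 4-methoxybenzyl (2R,3S,6Z)-8-hydroxy-8-methyl-2-[5-(2-methyl-1,3-dioxolan-2-yl)pent-1-en-2-yl]-3-(2-oxoethyl)non-6-en-4-ynoate
Product: 22 4-methoxybenzyl (2R,3S)-3-[(1E)-1-(5,5-dimethylfuran-2(5H)-ylidene)-2-oxoethyl]-2-[5-(2-methyl-1,3-dioxolan-2-yl)pent-1-en-2-yl]-5-oxopentanoate, via dienol ether 21 (not isolated)
Conditions: Ph3PAuCl/AgOTf (2 mol%), CH2Cl2, 0 °C; then solution transferred to (chloromethylene)dimethyliminium chloride (1.3 equiv), pyridine (3 equiv), CH2Cl2, −20 → 0 °C; aq. NaOAc, rt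
Reagents that add atoms: (chloromethylene)dimethyliminium chloride, C[N+](C)=CCl.[Cl-]; water, O
Why: Gold-catalysed cycloisomerisation (anti 5-exo-dig attack of the tertiary hydroxyl of the (Z)-enynol) should give the (Z)-2-alkylidene-2,5-dihydrofuran 21, whose enol-ether β-carbon is the only position that leads to an oxygen-stabilised cation and is formylated in a Vilsmeier–Haack reaction; the push–pull alkene can equilibrate and should settle with the bulky C3 substituent cis to the ring oxygen (E).

**Step 12**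
Reactants: 22 4-methoxybenzyl (2R,3S)-3-[(1E)-1-(5,5-dimethylfuran-2(5H)-ylidene)-2-oxoethyl]-2-[5-(2-methyl-1,3-dioxolan-2-yl)pent-1-en-2-yl]-5-oxopentanoate
Product: 23 (2R,3S)-3-[(1E)-1-(5,5-dimethylfuran-2(5H)-ylidene)-2-oxoethyl]-2-(6-oxohept-1-en-2-yl)-5-oxopentanoic acid (target, CNP0150297.1)
Conditions: TFA/H2O/CH2Cl2 (10:5:85), 0 °C → rt
Reagents that add atoms: water, O
Why: Mild acidolysis cleaves the 4-methoxybenzyl ester through the stabilised benzylic cation and hydrolyses the dioxolane to the methyl ketone, conditions under which the vinylogous formate and both stereocentres should persist.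

**Compound list**

1 | 3-(trimethylsilyl)prop-2-ynal | C[Si](C)(C)C#CC=O | starting material
2 | (triphenylphosphoranylidene)acetaldehyde | O=CC=P(c1ccccc1)(c1ccccc1)c1ccccc1 | starting material
3 | (2E)-5-(trimethylsilyl)pent-2-en-4-ynal | C[Si](C)(C)C#C/C=C/C=O | intermediate
4 | allenylboronic acid pinacol ester | C=C=CB1OC(C)(C)C(C)(C)O1 | starting material
5 | O-pinacolboryl ether of 6 | C#CC[C@H](OB1OC(C)(C)C(C)(C)O1)/C=C/C#C[Si](C)(C)C | intermediate
6 | (4S,5E)-8-(trimethylsilyl)oct-5-ene-1,7-diyn-4-ol | C#CC[C@H](O)/C=C/C#C[Si](C)(C)C | intermediate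
7 | (4S,5E)-4-(tert-butyldimethylsilyloxy)-8-(trimethylsilyl)oct-5-ene-1,7-diyne | C#CC[C@H](O[Si](C)(C)C(C)(C)C)/C=C/C#C[Si](C)(C)C | intermediate
8 | 2-(3-bromopropyl)-2-methyl-1,3-dioxolane | CC1(CCCBr)OCCO1 | starting material
9 | [3-(2-methyl-1,3-dioxolan-2-yl)propyl]magnesium bromide | CC1(CCC[Mg]Br)OCCO1 | intermediate
10 | (1E,4S,5E)-alkenylcopper from syn-carbocupration of 7 | [Cu]/C=C(\CCCC1(C)OCCO1)C[C@H](O[Si](C)(C)C(C)(C)C)/C=C/C#C[Si](C)(C)C | intermediate
11 | (2E,5S,6E)-5-(tert-butyldimethylsilyloxy)-3-[3-(2-methyl-1,3-dioxolan-2-yl)propyl]-9-(trimethylsilyl)nona-2,6-dien-8-ynoic acid | OC(=O)/C=C(\CCCC1(C)OCCO1)C[C@H](O[Si](C)(C)C(C)(C)C)/C=C/C#C[Si](C)(C)C | intermediate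
12 | (2E,5S,6E)-5-hydroxy-3-[3-(2-methyl-1,3-dioxolan-2-yl)propyl]nona-2,6-dien-8-ynoic acid | OC(=O)/C=C(\CCCC1(C)OCCO1)C[C@H](O)/C=C/C#C | intermediate
13 | ethyl (2Z)-3-iodoprop-2-enoate | CCOC(=O)/C=C\I | starting material
14 | methylmagnesium bromide | C[Mg]Br | starting material
15 | (3Z)-4-iodo-2-methylbut-3-en-2-ol | CC(C)(O)/C=C\I | intermediate
16 | (2E,5S,6E,10Z)-5,12-dihydroxy-12-methyl-3-[3-(2-methyl-1,3-dioxolan-2-yl)propyl]trideca-2,6,10-trien-8-ynoic acid | OC(=O)/C=C(\CCCC1(C)OCCO1)C[C@H](O)/C=C/C#C/C=C\C(C)(C)O | intermediate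
17 | tripotassium salt of 16 (carboxylate, 5-alkoxide, 12-alkoxide) | [O-]C(=O)/C=C(\CCCC1(C)OCCO1)C[C@H]([O-])/C=C/C#C/C=C\C(C)(C)[O-].[K+].[K+].[K+] | intermediate
18 | tripotassium (E)-enolate of 19 (carboxylate, aldehyde enolate, tertiary alkoxide) | C=C(CCCC1(C)OCCO1)[C@H](C(=O)[O-])[C@H](/C=C/[O-])C#C/C=C\C(C)(C)[O-].[K+].[K+].[K+] | intermediate
19 | (2R,3S,6Z)-8-hydroxy-8-methyl-2-[5-(2-methyl-1,3-dioxolan-2-yl)pent-1-en-2-yl]-3-(2-oxoethyl)non-6-en-4-ynoic acid | C=C(CCCC1(C)OCCO1)[C@H](C(=O)O)[C@H](CC=O)C#C/C=C\C(C)(C)O | intermediate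
20 | 4-methoxybenzyl ester of 19 | C=C(CCCC1(C)OCCO1)[C@H](C(=O)OCc2ccc(OC)cc2)[C@H](CC=O)C#C/C=C\C(C)(C)O | intermediate
21 | 4-methoxybenzyl (2R,3R)-3-[(Z)-(5,5-dimethylfuran-2(5H)-ylidene)methyl]-2-[5-(2-methyl-1,3-dioxolan-2-yl)pent-1-en-2-yl]-5-oxopentanoate | C=C(CCCC1(C)OCCO1)[C@H](C(=O)OCc2ccc(OC)cc2)[C@H](CC=O)/C=C3/C=CC(C)(C)O3 | intermediate
22 | 4-methoxybenzyl (2R,3S)-3-[(1E)-1-(5,5-dimethylfuran-2(5H)-ylidene)-2-oxoethyl]-2-[5-(2-methyl-1,3-dioxolan-2-yl)pent-1-en-2-yl]-5-oxopentanoate | C=C(CCCC1(C)OCCO1)[C@H](C(=O)OCc2ccc(OC)cc2)[C@H](CC=O)/C(C=O)=C3/C=CC(C)(C)O3 | intermediate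
23 | (2R,3S)-3-[(1E)-1-(5,5-dimethylfuran-2(5H)-ylidene)-2-oxoethyl]-2-(6-oxohept-1-en-2-yl)-5-oxopentanoic acid | C=C(CCCC(C)=O)[C@H](C(=O)O)[C@H](CC=O)/C(C=O)=C1/C=CC(C)(C)O1 | target

**Step count and risks**

Total steps: 12. Longest linear sequence: 10 (steps 1, 2, 3, 5, 6, 8, 9, 10, 11, 12).

Steps most likely to fail:

1. Step 9. The tripotassium salt may dissolve poorly and rearrange sluggishly, or part of the material may pass through a boat or an axial-oxyanion chair transition state, which would erode diastereo- and enantiopurity. Fallback: setting out from 16, the acid would first be esterified with O-(4-methoxybenzyl)-N,N′-diisopropylisourea (THF, rt) to give the 4-methoxybenzyl ester of 16 F1. Its dipotassium dialkoxide (KH, 18-crown-6, THF, −20 → 0 °C, AcOH quench) would then undergo the sigmatropic shift as a neutral-ester substrate, kept cold to limit fragmentation. This comes back to the route at 20.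

2. Step 11. The chloroiminium salt may attack the enol of the free aldehyde competitively, or the dienol ether may hydrolyse under the acidic formylation conditions before it is formylated. Fallback: setting out from 20, iodocyclisation (NIS, NaHCO3, MeCN, 0 °C; anti 5-exo-dig) would give the 4-methoxybenzyl (2R,3S)-3-[(E)-(5,5-dimethylfuran-2(5H)-ylidene)iodomethyl]-2-[5-(2-methyl-1,3-dioxolan-2-yl)pent-1-en-2-yl]-5-oxopentanoate F2. Palladium-catalysed reductive carbonylation of this vinyl iodide (Pd(PPh3)4, CO 1 atm, Bu3SnH by slow addition, THF, 50 °C) would install the formyl group with the geometry already fixed. This comes back to the route at 22.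

3. Step 5. Carbocupration of the polyunsaturated alkyne may be incomplete or regio-unselective, or the alkenylcopper may be protonated instead of carboxylated. Fallback: setting out from 7, the acetylide (n-BuLi, THF, −78 °C) would be trapped with methyl chloroformate to give the ynoate methyl (5S,6E)-5-(tert-butyldimethylsilyloxy)-9-(trimethylsilyl)non-6-ene-2,8-diynoate F3. Anti-hydroiodination (NaI, AcOH, MeCN, 40 °C) would give the (Z)-β-iodoenoate methyl (2Z,5S,6E)-5-(tert-butyldimethylsilyloxy)-3-iodo-9-(trimethylsilyl)nona-2,6-dien-8-ynoate F4. Stereoretentive iron-catalysed coupling with Grignard 9 (Fe(acac)3 5 mol%, THF/NMP, −30 °C) would give the methyl ester of 11 F5, and Me3SnOH (1,2-dichloroethane, 70 °C; dilute HCl work-up) would cleave the methyl ester. This comes back to the route at 11.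

**Further compounds**

F1 | step 9 | 4-methoxybenzyl (2E,5S,6E,10Z)-5,12-dihydroxy-12-methyl-3-[3-(2-methyl-1,3-dioxolan-2-yl)propyl]trideca-2,6,10-trien-8-ynoate | COc1ccc(COC(=O)/C=C(\CCCC2(C)OCCO2)C[C@H](O)/C=C/C#C/C=C\C(C)(C)O)cc1
F2 | step 11 | 4-methoxybenzyl (2R,3S)-3-[(E)-(5,5-dimethylfuran-2(5H)-ylidene)iodomethyl]-2-[5-(2-methyl-1,3-dioxolan-2-yl)pent-1-en-2-yl]-5-oxopentanoate | C=C(CCCC1(C)OCCO1)[C@H](C(=O)OCc2ccc(OC)cc2)[C@H](CC=O)/C(I)=C3/C=CC(C)(C)O3
F3 | step 5 | methyl (5S,6E)-5-(tert-butyldimethylsilyloxy)-9-(trimethylsilyl)non-6-ene-2,8-diynoate | COC(=O)C#CC[C@H](O[Si](C)(C)C(C)(C)C)/C=C/C#C[Si](C)(C)C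
F4 | step 5 | methyl (2Z,5S,6E)-5-(tert-butyldimethylsilyloxy)-3-iodo-9-(trimethylsilyl)nona-2,6-dien-8-ynoate | COC(=O)/C=C(\I)C[C@H](O[Si](C)(C)C(C)(C)C)/C=C/C#C[Si](C)(C)C
F5 | step 5 | methyl (2E,5S,6E)-5-(tert-butyldimethylsilyloxy)-3-[3-(2-methyl-1,3-dioxolan-2-yl)propyl]-9-(trimethylsilyl)nona-2,6-dien-8-ynoate | COC(=O)/C=C(\CCCC1(C)OCCO1)C[C@H](O[Si](C)(C)C(C)(C)C)/C=C/C#C[Si](C)(C)C
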